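A unit of solid substrate charged is the measure here: the reckoning asks what fraction of such units meets partner in time to become target.

    solid substrate ⇌ dissolved substrate, rate k1*(cs1 - [dissolved substrate]) while solid is left; crystals form when [dissolved substrate] > cs1 (cs1 = 1.5 M, k1 = 4.3 × 10⁻⁴ s⁻¹)
    dissolved substrate + partner → target (k2 = 1.5 × 10⁻⁴ M⁻¹ s⁻¹)
    dissolved substrate + target → side product (k3 = 4.3 × 10⁻⁴ M⁻¹ s⁻¹)
    2 partner → self-condensation product (k4 = 7.5 × 10⁻⁵ M⁻¹ s⁻¹)
    partner → decomposed reagent (k5 = 0.0011 s⁻¹)

solid substrate 2.0 M; partner 2.60 M; time 40 min

1. target at 40 min, in percent of the solid substrate charged
2. concentration of dissolved substrate in solution at 40 min, in percent of saturation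

- percent here means solid substrate units held: one side product counts as two
- a doubled species enters its step squared and goes two at a time
- solid substrate is a solid; its amount is given per volume of the solution
- at the start none of the solid substrate is in solution
- dissolved substrate means what is dissolved; the solid is not counted in it
- run time (flask): 40 min

Each end is simple by hand. At the start, the empty solution lets [dissolved substrate] rise at the full dissolving rate; later it levels towards solubility, and one exponential with time constant 38.8 min joins the two ends. Partner is lost faster by decomposition, 0.0660 min⁻¹, than by self-condensation, 0.0234 min⁻¹ at the charge, so it is taken to decay exponentially. Multiplying the two curves by the target step's constant, integrating over unlimited time and dividing by the charge gives 7.47%. This is the meeting number, the target per unit of solid substrate charged if decomposition were partner's one loss and target were never consumed.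

One number is not enough. Adding self-condensation's starting rate to both decay rates lowers it to 4.40%. The side-product step, with a constant 2.87 times the target step's, then consumes target, so the reckoning commits to a little under that. The same curve puts [dissolved substrate] at 64.4% of saturation, less what is consumed.

The forecast gave 3.5% and 59%, holding that “the substrate dissolves slowly, so little target forms”.

The flask gives 3.01% and 59.6%.

At 40.0 min, partner's half-life by decomposition is 11 min, shorter than the 86 min by the target step. This flask's target is 0.403 of its meeting number.

In the neighbour flask charged with 0.80 M of solid substrate, the dissolving curve is held flat once it reaches that charge, below the solubility of 1.5 M, and the meeting number so capped is 17.4%. The same fraction then gives 7.02%, and the simulation of that neighbour flask gives 7.55%, somewhat more than the reckoning.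

The constants used here stand for no real mixture; the run is a simulation.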